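**Strategy.** The route rests on treating the C7(OH)–C8(OAr) pair (C7 benzylic, C8 methyl-bearing) as the product of a syn H–OH addition across a C7=C8 enol ether. Because C8 carries only H, methyl and the aryloxy oxygen, the whole neolignan core maps onto an achiral (Z)-1-aryl-2-aryloxypropene. Asymmetric hydroboration–oxidation of that enol ether forms the C7–O and C8–H bonds in one operation: the Z geometry is translated into the erythro relationship and the chiral borane fixes 7R,8S. The hindered 2,6-dimethoxyaryl ether bond is made beforehand at an sp2 carbon by copper-catalysed coupling of a (Z)-alkenyl iodide with the phenol, so no SN2 reaction at C8 and no ketone reduction is used.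

Key step: step 3

Remark on the chemistry: the alkenylstannane of the last step and the TMEDA adduct of monoisopinocampheylborane derived from (−)-α-pinene are taken as purchasable. The facial sense of the hydroboration is assigned by analogy with simple trisubstituted alkenes; the antipodal borane would be used should the sense be opposite.

**Step 1**
Reactants: 1 3,4-dimethoxybenzaldehyde; 2 ethyltriphenylphosphonium iodide
Product: 6 (Z)-4-(2-iodoprop-1-en-1-yl)-1,2-dimethoxybenzene, via ethylidenetriphenylphosphorane 3 (not isolated), via (1-iodoethyl)triphenylphosphonium iodide 4 (not isolated), via (1-iodoethylidene)triphenylphosphorane 5 (not isolated)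
Conditions: 2, n-BuLi, THF, 0 °C; I2, −78 °C; NaHMDS, −20 °C; then 1, −78 → −20 °C
Reagents that add atoms: iodine (II)
Why: Stork–Zhao-type Wittig olefination with the α-iodo ylide runs under kinetic control through the cis-oxaphosphetane, which should place iodine cis to the aryl group and give the Z iodoalkene; no stereocentre is formed.

**Step 2**
Reactants: 6 (Z)-4-(2-iodoprop-1-en-1-yl)-1,2-dimethoxybenzene; 7 4-bromo-2,6-dimethoxyphenol
Product: 8 (Z)-5-bromo-2-{[1-(3,4-dimethoxyphenyl)prop-1-en-2-yl]oxy}-1,3-dimethoxybenzene
Conditions: CuI (10 mol %), N,N-dimethylglycine·HCl (30 mol %), Cs2CO3, dioxane, 90 °C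
Reagents that add atoms: none
Why: Ullmann-type Cu(I)-catalysed C(sp2)–O coupling of an alkenyl iodide with a phenoxide proceeds with retention of alkene geometry, and the alkenyl iodide should react far faster than the electron-rich aryl bromide of 7, so the hindered ether bond is made without any substitution at a saturated carbon.

**Step 3**
Reactants: 8 (Z)-5-bromo-2-{[1-(3,4-dimethoxyphenyl)prop-1-en-2-yl]oxy}-1,3-dimethoxybenzene
Product: 10 (1R,2S)-2-(4-bromo-2,6-dimethoxyphenoxy)-1-(3,4-dimethoxyphenyl)propan-1-ol, via alkyl(isopinocampheyl)borane 9 (not isolated)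
Conditions: (IpcBH2)2·TMEDA [from (−)-α-pinene], BF3·OEt2, THF, 25 °C, filtered; 8, THF, −25 °C; then aq NaOH, 30% H2O2, 0 °C
Reagents that add atoms: hydrogen peroxide (OO)
Why: Concerted four-centre syn addition of the B–H bond of monoisopinocampheylborane across C7=C8 places boron on C7 and hydrogen on C8, and alkaline peroxide then replaces boron by oxygen through a 1,2-shift with retention; the closest known reaction type is the Brown asymmetric hydroboration–oxidation of trisubstituted alkenes and of enol ethers. No ring is closed. The relative configuration is fixed by the substrate, because syn addition to the Z isomer, in which aryl and aryloxy are cis, can only give the erythro (anti) pair. The absolute configuration is fixed by the reagent: by analogy with the sense known for trisubstituted alkenes, the borane from (−)-α-pinene should add to the Re face of C7 and so give 7R and, with it, 8S. The step needs regioselectivity for boron at C7, which is secured by the oxygen lone pair that makes C7 the nucleophilic β-carbon of the enol ether and by C7 being the less substituted, benzylic terminus. It also needs the β-aryloxy organoborane 9 to survive until oxidation, which the low temperature, the removal of the TMEDA·BF3 salt by filtration and immediate oxidation should secure.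

**Step 4**
Reactants: 10 (1R,2S)-2-(4-bromo-2,6-dimethoxyphenoxy)-1-(3,4-dimethoxyphenyl)propan-1-ol; 11 (E)-3-(tributylstannyl)prop-2-en-1-ol
Product: 12 (1R,2S)-1-(3,4-dimethoxyphenyl)-2-{4-[(E)-3-hydroxyprop-1-en-1-yl]-2,6-dimethoxyphenoxy}propan-1-ol
Conditions: Pd(P(t-Bu)3)2 (5 mol %), CsF, dioxane, 90 °C
Reagents that add atoms: none
Why: Stille cross-coupling with fluoride activation transfers the alkenyl group to the electron-rich aryl bromide with retention of E geometry and tolerates both free hydroxyl groups, so neither stereocentre is touched.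

**Compound list**
1 | 3,4-dimethoxybenzaldehyde | COc1ccc(C=O)cc1OC | starting material
2 | ethyltriphenylphosphonium iodide | CC[P+](c1ccccc1)(c1ccccc1)c1ccccc1.[I-] | starting material
3 | ethylidenetriphenylphosphorane | CC=P(c1ccccc1)(c1ccccc1)c1ccccc1 | intermediate
4 | (1-iodoethyl)triphenylphosphonium iodide | CC(I)[P+](c1ccccc1)(c1ccccc1)c1ccccc1.[I-] | intermediate
5 | (1-iodoethylidene)triphenylphosphorane | CC(I)=P(c1ccccc1)(c1ccccc1)c1ccccc1 | intermediate
6 | (Z)-4-(2-iodoprop-1-en-1-yl)-1,2-dimethoxybenzene | COc1ccc(/C=C(/C)I)cc1OC | intermediate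
7 | 4-bromo-2,6-dimethoxyphenol | COc1cc(Br)cc(OC)c1O | starting material
8 | (Z)-5-bromo-2-{[1-(3,4-dimethoxyphenyl)prop-1-en-2-yl]oxy}-1,3-dimethoxybenzene | COc1ccc(/C=C(/C)Oc2c(OC)cc(Br)cc2OC)cc1OC | intermediate
9 | [(1R,2S)-2-(4-bromo-2,6-dimethoxyphenoxy)-1-(3,4-dimethoxyphenyl)propyl](isopinocampheyl)borane, Ipc from (−)-α-pinene | C[C@@H]1[C@@H]([BH][C@H](c3ccc(OC)c(OC)c3)[C@H](C)Oc3c(OC)cc(Br)cc3OC)C[C@H]2C[C@@H]1C2(C)C | intermediate
10 | (1R,2S)-2-(4-bromo-2,6-dimethoxyphenoxy)-1-(3,4-dimethoxyphenyl)propan-1-ol | COc1ccc([C@@H](O)[C@H](C)Oc2c(OC)cc(Br)cc2OC)cc1OC | intermediate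
11 | (E)-3-(tributylstannyl)prop-2-en-1-ol | CCCC[Sn](CCCC)(CCCC)/C=C/CO | starting material
12 | (1R,2S)-1-(3,4-dimethoxyphenyl)-2-{4-[(E)-3-hydroxyprop-1-en-1-yl]-2,6-dimethoxyphenoxy}propan-1-ol | COc1ccc([C@@H](O)[C@H](C)Oc2c(OC)cc(/C=C/CO)cc2OC)cc1OC | target

**Step count.** Total: 4 steps. Longest linear sequence: 4 steps (1 → 6 → 8 → 10 → 12).

**Steps most likely to fail**

1. Step 3. The organoborane may lose boron and the β-aryloxy group by elimination before oxidation, or the borane may discriminate poorly between the two faces of the enol ether. The fallback sets out from 7 and returns at 10. Mitsunobu reaction of 7 with ethyl (R)-lactate (PPh3, DIAD, THF) would give, with inversion, ethyl (S)-2-(4-bromo-2,6-dimethoxyphenoxy)propanoate F1. Treatment with MeNHOMe·HCl and i-PrMgCl would give (S)-2-(4-bromo-2,6-dimethoxyphenoxy)-N-methoxy-N-methylpropanamide F2. Addition of 3,4-dimethoxyphenylmagnesium bromide would give (S)-2-(4-bromo-2,6-dimethoxyphenoxy)-1-(3,4-dimethoxyphenyl)propan-1-one F3. Chelation-controlled reduction with Zn(BH4)2 in Et2O at −20 °C should then deliver the anti alcohol 10, which enters step 4.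

2. Step 2. C–O bond formation with the doubly ortho-substituted phenoxide may be slow, which would allow dehydroiodination of the alkenyl iodide to the alkyne or erosion of alkene geometry at 90 °C. The fallback sets out from 6 and returns at 8. Iodine–lithium exchange on 6 (t-BuLi, Et2O, −78 °C), trapping with B(OMe)3 and treatment with KHF2 would give potassium (E)-[1-(3,4-dimethoxyphenyl)prop-1-en-2-yl]trifluoroborate F4. Oxidative Chan–Lam-type coupling of this salt with 7 (Cu(OAc)2, DMAP, 4 Å MS, O2, CH2Cl2, room temperature) should give 8 with retention of geometry. This inverts the polarity of the alkenyl partner and avoids heat and carbonate base.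

3. Step 1. Z selectivity of the iodo-olefination may erode with the aromatic aldehyde, and proton transfer to the ylide may give the non-iodinated alkene. The fallback sets out from 1 and returns at 8. Ramirez olefination of 1 (CBr4, PPh3, CH2Cl2, 0 °C) would give 4-(2,2-dibromovinyl)-1,2-dimethoxybenzene F5. Trans-selective Negishi monomethylation (Me2Zn, Pd(P(t-Bu)3)2, THF, 0 °C), in which only the bromide trans to the aryl group undergoes oxidative addition, would give (Z)-4-(2-bromoprop-1-en-1-yl)-1,2-dimethoxybenzene F6. This bromide would take the place of 6 in the copper-catalysed coupling with 7 and give 8.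

**Further compounds**
F1 | step 3 | ethyl (S)-2-(4-bromo-2,6-dimethoxyphenoxy)propanoate | C[C@H](Oc1c(OC)cc(Br)cc1OC)C(=O)OCC
F2 | step 3 | (S)-2-(4-bromo-2,6-dimethoxyphenoxy)-N-methoxy-N-methylpropanamide | C[C@H](Oc1c(OC)cc(Br)cc1OC)C(=O)N(C)OC
F3 | step 3 | (S)-2-(4-bromo-2,6-dimethoxyphenoxy)-1-(3,4-dimethoxyphenyl)propan-1-one | C[C@H](Oc1c(OC)cc(Br)cc1OC)C(=O)c1ccc(OC)c(OC)c1
F4 | step 2 | potassium (E)-[1-(3,4-dimethoxyphenyl)prop-1-en-2-yl]trifluoroborate | COc1ccc(/C=C(/C)[B-](F)(F)F)cc1OC.[K+]
F5 | step 1 | 4-(2,2-dibromovinyl)-1,2-dimethoxybenzene | COc1ccc(C=C(Br)Br)cc1OC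
F6 | step 1 | (Z)-4-(2-bromoprop-1-en-1-yl)-1,2-dimethoxybenzene | COc1ccc(/C=C(/C)Br)cc1OC
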